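A direct plan would take methyl 1H-indole-3-carboxylate A1, brominate it twice to methyl 5,6-dibromo-1H-indole-3-carboxylate A2, hydrolyse and decarboxylate that ester to 5,6-dibromo-1H-indole A3, and brominate C3 of A3 with NBS. Its weakest steps would be:
- the double ring bromination of A1 to A2: C5/C6 selectivity over C2, C4 and C7 would rest on a small electronic bias and on one isomer crystallising;
- the hydrolysis–decarboxylation of A2 to A3: the ester would serve only as a blocking group, so two of three steps would put it on and take it off (alkali, about 150 °C) without adding an atom of the target;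
- the last bromination, of the free N–H indole A3: over-bromination at C2 and oxidation would threaten the most advanced material and a labile product.

**Plan of the new route**
Cuts: C3–C3a (with a dinitrogen unit re-inserted between N1 and C3a), then N1–C2; target ⇐ 1-(2-bromoethenyl)-5,6-dibromobenzotriazole ⇐ 5,6-dibromobenzotriazole + 1,2-dibromoethene ⇐ 4,5-dibromobenzene-1,2-diamine.
Rings: benzene (bought with both Br), then triazole, then the pyrrole ring last, by photochemical loss of dinitrogen and C–C closure.
Enabling feature: the C5–Br/C6–Br pair makes C3a and C7a equivalent, so either triazole-bearing carbon may become C3a; C3 bears one H, so the 3H-indole formed first aromatises with Br still on C3.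
All bromines arrive in building blocks: no indole is brominated, no blocking group is put on or taken off, and the labile N–H 3-bromoindole appears only at the end, under neutral conditions.

Key step: step 3

Remark: 4 is drawn as its E isomer; the commercial E/Z mixture would serve equally, since the alkene geometry of 5 is lost in step 3.

Step 1
Reactants: 1 4,5-dibromobenzene-1,2-diamine
Product: 3 5,6-dibromo-1H-benzotriazole, via 2-amino-4,5-dibromobenzenediazonium acetate 2 (not isolated)
Conditions: NaNO2 (1.1 equiv), AcOH/H2O, 5 °C then rt
Reagents that add atoms: sodium nitrite, [Na+].[O-]N=O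
Why: Diazotisation of one amino group and capture of the diazonium ion by the neighbouring amino group (the classical benzotriazole synthesis) should close the triazole ring, the aryl bromides being inert and no stereocentre being formed.

Step 2
Reactants: 3 5,6-dibromo-1H-benzotriazole; 4 (E)-1,2-dibromoethene
Product: 5 5,6-dibromo-1-[(E)-2-bromoethenyl]-1H-benzotriazole
Conditions: 4 (5 equiv), CuI (10 mol %), trans-N,N′-dimethylcyclohexane-1,2-diamine (20 mol %), K3PO4 (2 equiv), toluene, 80 °C, sealed tube; chromatography
Reagents that add atoms: none
Why: Copper-catalysed Ullmann–Goldberg N-alkenylation of the azole N–H with a vinyl bromide should proceed with retention of alkene geometry; the vinyl C–Br bonds of the excess of 4 should react before the aryl C–Br bonds, the excess should hold substitution to one carbon of 4, and since N1 and N3 of 3 are equivalent only the minor N2 isomer has to be removed.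

Step 3
Reactants: 5 5,6-dibromo-1-[(E)-2-bromoethenyl]-1H-benzotriazole
Product: 7 3,5,6-tribromo-1H-indole, via 3,5,6-tribromo-3H-indole 6 (not isolated)
Conditions: hν (300 nm, Pyrex), degassed MeCN (0.005 M), 20 °C, flow cell
Reagents that add atoms: none
Why: Excitation of the benzotriazole chromophore should cleave the N1–N2 bond, and loss of dinitrogen from the ring-opened diazo imine leaves a 1,3-diradical (iminocarbene) with spin on the ring carbon that carried N3 and on the 1-azaallyl unit N1–C2–C3. Recombination of that ring carbon with the bromine-bearing vinyl carbon forms the C3–C3a bond, a five-atom, six-electron closure (1,5-electrocyclisation of the iminocarbene C3a–C7a=N1–C2=C3) that gives the 3H-indole 6, whose C3–H then shifts to nitrogen to give the aromatic 1H-indole with bromine left on C3. The closest known reaction type is the photochemical Graebe–Ullmann-type ring contraction of 1-alkenylbenzotriazoles to indoles. The C3 stereocentre of 6 arises as a racemate and vanishes on tautomerisation, so no stereocontrol is needed. Regioselectivity is not in question, because the C5–Br/C6–Br pair makes the two triazole-bearing ring carbons of 5 equivalent. The step needs loss of dinitrogen to outrun homolysis of the C–Br bonds, which irradiation at the long-wavelength edge of the absorption, high dilution, a solvent that is a poor hydrogen donor and removal of the product from the light in flow should secure.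

**Compound list**
1 | 4,5-dibromobenzene-1,2-diamine | Nc1cc(Br)c(Br)cc1N | starting material
2 | 2-amino-4,5-dibromobenzenediazonium acetate | CC(=O)[O-].Nc1cc(Br)c(Br)cc1[N+]#N | intermediate (not isolated)
3 | 5,6-dibromo-1H-benzotriazole | Brc1cc2[nH]nnc2cc1Br | intermediate
4 | (E)-1,2-dibromoethene | Br/C=C/Br | starting material
5 | 5,6-dibromo-1-[(E)-2-bromoethenyl]-1H-benzotriazole | Br/C=C/n1nnc2cc(Br)c(Br)cc21 | intermediate
6 | 3,5,6-tribromo-3H-indole (racemic) | BrC1C=Nc2cc(Br)c(Br)cc12 | intermediate (not isolated)
7 | 3,5,6-tribromo-1H-indole | Brc1cc2[nH]cc(Br)c2cc1Br | target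

Total step count: 3. Longest linear sequence: 3 steps (1 → 3 → 5 → 7).

**Steps most likely to fail**

Step 3. Homolysis of carbon–bromine bonds under irradiation (above all in the vinyl bromide and in the 3-bromoindole as it forms) may compete with loss of dinitrogen, and the diradical may abstract hydrogen in place of closing the ring. Fallback, setting out from 1 and coming back at 7: the pyrrole ring would be closed in the dark by aminobromination of an alkyne. Tetrazotisation of 1 (nitrosylsulfuric acid in H2SO4/H3PO4, 0 °C, the strong acid holding the second amino group protonated so that the triazole does not close) would give 4,5-dibromobenzene-1,2-bis(diazonium) bis(hydrogen sulfate) F1, which with aqueous KI would give 1,2-dibromo-4,5-diiodobenzene F2 (also an article of commerce). Copper-catalysed amination of one C–I bond (CuI, L-proline, aqueous NH3, DMSO) would give 4,5-dibromo-2-iodoaniline F3. Sonogashira coupling at the C–I bond with ethynyltrimethylsilane (PdCl2(PPh3)2, CuI, Et3N, rt) would give 4,5-dibromo-2-[(trimethylsilyl)ethynyl]aniline F4. A 5-endo-dig aminobromination (PdBr2 cat., CuBr2, THF, rt) would give 3,5,6-tribromo-2-(trimethylsilyl)-1H-indole F5, in which the silyl group shields C2 while the C3–Br bond is made together with the ring. Tetrabutylammonium fluoride in THF would then remove the silyl group and return the route at 7.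

Step 2. Copper may insert into the aryl carbon–bromine bonds (self-coupling of 3), both bromines of 4 may be substituted, and alkenylation may go to N2. Fallback, setting out from 3 and coming back at 5: conjugate addition of 3 to methyl propiolate (DABCO cat., MeCN, rt) would give methyl (E)-3-(5,6-dibromo-1H-benzotriazol-1-yl)prop-2-enoate F6. LiOH in aqueous THF, then acid, would give (E)-3-(5,6-dibromo-1H-benzotriazol-1-yl)prop-2-enoic acid F7. Bromodecarboxylation of this unsaturated acid (catalytic Hunsdiecker reaction: NBS, LiOAc cat., MeCN/H2O, rt) would return the route at 5 without copper and without a vinyl halide electrophile.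

Step 1. The diazonium ion may couple with diamine that has not yet reacted (triazene and azo oligomers), favoured by poor solubility of the dibromodiamine in aqueous acid. Fallback, setting out from 1 and coming back at 3: mono-acetylation of 1 (Ac2O, 1 equiv, THF, 0 °C) would give N-(2-amino-4,5-dibromophenyl)acetamide F8. Its diazotisation in homogeneous organic solution (tert-butyl nitrite, AcOH/THF, 0 °C) would be captured by the amide nitrogen to give 1-(5,6-dibromo-1H-benzotriazol-1-yl)ethan-1-one F9. Methanolysis (K2CO3, MeOH, rt) would return the route at 3.

**Further compounds**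
F1 | step 3 | 4,5-dibromobenzene-1,2-bis(diazonium) bis(hydrogen sulfate) | N#[N+]c1cc(Br)c(Br)cc1[N+]#N.OS(=O)(=O)[O-].OS(=O)(=O)[O-]
F2 | step 3 | 1,2-dibromo-4,5-diiodobenzene | Brc1cc(I)c(I)cc1Br
F3 | step 3 | 4,5-dibromo-2-iodoaniline | Nc1cc(Br)c(Br)cc1I
F4 | step 3 | 4,5-dibromo-2-[(trimethylsilyl)ethynyl]aniline | C[Si](C)(C)C#Cc1cc(Br)c(Br)cc1N
F5 | step 3 | 3,5,6-tribromo-2-(trimethylsilyl)-1H-indole | C[Si](C)(C)c1[nH]c2cc(Br)c(Br)cc2c1Br
F6 | step 2 | methyl (E)-3-(5,6-dibromo-1H-benzotriazol-1-yl)prop-2-enoate | COC(=O)/C=C/n1nnc2cc(Br)c(Br)cc21
F7 | step 2 | (E)-3-(5,6-dibromo-1H-benzotriazol-1-yl)prop-2-enoic acid | OC(=O)/C=C/n1nnc2cc(Br)c(Br)cc21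
F8 | step 1 | N-(2-amino-4,5-dibromophenyl)acetamide | CC(=O)Nc1cc(Br)c(Br)cc1N
F9 | step 1 | 1-(5,6-dibromo-1H-benzotriazol-1-yl)ethan-1-one | CC(=O)n1nnc2cc(Br)c(Br)cc21
A1 | direct plan | methyl 1H-indole-3-carboxylate | COC(=O)c1c[nH]c2ccccc12
A2 | direct plan | methyl 5,6-dibromo-1H-indole-3-carboxylate | COC(=O)c1c[nH]c2cc(Br)c(Br)cc12
A3 | direct plan | 5,6-dibromo-1H-indole | Brc1cc2cc[nH]c2cc1Br
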